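**Plan**
- Retrosynthesis first removes nine O–methyl groups, then cuts the ring B–ring C ether C–O bond and the ring A–ring B ether C–O bond (both Ullmann), and takes the ether oxygen at C3 of ring C back to a C–H bond by way of a formyl group.
- Feature: without that C3 oxygen, rings C and D are a symmetrical 2,2',4,4',6,6'-hexaoxygenated biphenyl, two phloroglucinol rings joined carbon to carbon at C1–C1'. Each ring maps onto one triacetic lactone unit, and the tetra-ortho-substituted C1–C1' axis maps onto a CH2–CH2 bond.
- The ring bonds C1–C2 (ring C) and C1'–C2' (ring D) are therefore cut to give an ethylene-bridged bis(4-methoxy-2-pyrone). Its CH2–CH2 bond is cut last, into a pyrone dienolate and a bromomethylpyrone.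
- Forward: the bis-pyrone is assembled by sp3–sp3 alkylation, rings C and D are closed together by a double pyrone-to-benzene isomerization, and the biphenyl is permethylated, mono-formylated and oxidized to the C3 phenol. Rings A and B are commercial arenes joined by one Ullmann coupling; the A–B bromide is then coupled to the C3 phenol and all methyl ethers are cleaved.
- Stereochemistry: none to set. The target has no stereocentre, and the C1–C1' axis is not stereogenic because ring D is symmetric about it.

Key step: step 3

Remark: all phenolic oxygens are carried as methyl ethers from step 4 onward, so a single BBr3 treatment ends the route.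

**Step 1**
Reactants: 1 4-methoxy-6-methyl-2H-pyran-2-one
Product: 2 6-(bromomethyl)-4-methoxy-2H-pyran-2-one
Conditions: NBS (1.05 equiv), AIBN (cat.), CCl4, reflux
Reagents that add atoms: N-bromosuccinimide, BrN1C(=O)CCC1=O
Why: Wohl–Ziegler radical bromination should take place at the 6-methyl group, the only allylic-type C–H position, while the non-polar radical conditions hold back electrophilic bromination at C3.

**Step 2**
Reactants: 1 4-methoxy-6-methyl-2H-pyran-2-one; 2 6-(bromomethyl)-4-methoxy-2H-pyran-2-one
Product: 4 6,6'-(ethane-1,2-diyl)bis(4-methoxy-2H-pyran-2-one), via lithium dienolate 3 (not isolated)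
Conditions: 1, LiN(iPr)2 (1.05 equiv), THF, −78 °C; then cannulated into 2, THF, −78 → −20 °C
Reagents that add atoms: none
Why: Deprotonation of the 6-methyl group gives the extended lithium dienolate 3, whose exocyclic carbon should displace bromide from the activated primary bromide 2 in an SN2 enolate alkylation, the usual way of extending this pyrone at C6, and inverse addition at low temperature limits proton exchange with 2 and 4.

**Step 3**
Reactants: 4 6,6'-(ethane-1,2-diyl)bis(4-methoxy-2H-pyran-2-one)
Product: 8 4,4'-dimethoxybiphenyl-2,2',6,6'-tetrol, via half-opened keto enoate 5 (not isolated), via pyronylmethyl resorcinol 6 (not isolated), via aryl keto enoate 7 (not isolated)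
Conditions: NaOMe (8 equiv), degassed MeOH, sealed tube, 100 °C, Ar; then aq. HCl, 0 °C
Reagents that add atoms: none
Why: Proposed new method: methoxide adds to a lactone carbonyl and opens that pyrone to a methyl (2E)-3-methoxy-5-oxo-2-enoate (5), the ketone enolate at the adjacent bridge CH2 attacks the ester carbonyl of its own chain and expels methoxide, and the resulting 5-methoxycyclohex-4-ene-1,3-dione tautomerizes to the resorcinol (6); the same sequence on the second pyrone (via 7) turns the former CH2–CH2 bond into the aryl–aryl bond of 8. The closest known reaction is the alkoxide-induced isomerization of 4-methoxy-6-methyl-2H-pyran-2-one to 5-methoxyresorcinol, an intramolecular Claisen (Dieckmann-type) condensation; new here are its twofold use on an ethylene-bridged bis-pyrone and a substituted CH2 as the nucleophilic carbon. Ring C and ring D each close in the 6-(enolendo)-exo-trig mode, which is favourable for enolates. No stereocentre is formed and the new axis is not stereogenic, since both rings are symmetric about it. The step needs C-acylation by the bridge carbons only: each bridge carbon is the sole enolizable position six atoms from its ester, the more acidic C4 methylene of the opened chain could close only a four-membered ring, and in strongly basic methanol any opened ketone should rest as its delocalized dienolate and so not serve as the acceptor for a 1,4-diketone aldol to a cyclopentenone. Exchange of the 4-methoxy group with methoxide is degenerate, and exclusion of oxygen protects the electron-rich phenoxide of 8.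

**Step 4**
Reactants: 8 4,4'-dimethoxybiphenyl-2,2',6,6'-tetrol
Product: 9 2,2',4,4',6,6'-hexamethoxy-1,1'-biphenyl
Conditions: Me2SO4 (6 equiv), K2CO3, acetone, reflux, Ar
Reagents that add atoms: dimethyl sulfate, COS(=O)(=O)OC
Why: Williamson O-methylation with Me2SO4 and K2CO3 in acetone is a weakly basic medium in which phloroglucinol-type phenols should be alkylated on oxygen and not on carbon.

**Step 5**
Reactants: 9 2,2',4,4',6,6'-hexamethoxy-1,1'-biphenyl
Product: 11 2,2',4,4',6,6'-hexamethoxybiphenyl-3-carbaldehyde, via iminium chloride 10 (not isolated)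
Conditions: POCl3 (0.8 equiv), DMF, 0 → 50 °C; then H2O, rt
Reagents that add atoms: N,N-dimethylformamide, CN(C)C=O; water, O
Why: In this Vilsmeier–Haack formylation the four free ring positions of 9 are equivalent and each lies between two methoxy groups as in 1,3,5-trimethoxybenzene, the iminium group of 10 deactivates its own ring, and a deficit of reagent should hold back attack on the second ring, with unreacted 9 recycled.

**Step 6**
Reactants: 11 2,2',4,4',6,6'-hexamethoxybiphenyl-3-carbaldehyde
Product: 13 2,2',4,4',6,6'-hexamethoxybiphenyl-3-ol, via aryl formate 12 (not isolated)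
Conditions: mCPBA (1.1 equiv), CH2Cl2, 0 °C → rt; aq. NaHCO3 wash; then K2CO3 (cat.), MeOH, rt
Reagents that add atoms: meta-chloroperoxybenzoic acid, OOC(=O)c1cccc(Cl)c1
Why: In this Baeyer–Villiger (Dakin-type) oxidation the aryl group flanked by two methoxy groups should migrate in preference to hydrogen to give formate 12, which is methanolysed to the phenol without isolation.

**Step 7**
Reactants: 14 3,5-dimethoxyphenol; 15 1,3-dibromo-5-methoxybenzene (3 equiv)
Product: 16 1-bromo-3-(3,5-dimethoxyphenoxy)-5-methoxybenzene
Conditions: CuI (10 mol %), picolinic acid (20 mol %), K3PO4, DMSO, 90 °C, Ar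
Reagents that add atoms: none
Why: In this copper-catalysed Ullmann diaryl ether synthesis the unhindered phenol 14 should react once with the symmetrical dibromide, because 15 is used in excess and the first aryloxy group does not activate the remaining bromide.

**Step 8**
Reactants: 13 2,2',4,4',6,6'-hexamethoxybiphenyl-3-ol; 16 1-bromo-3-(3,5-dimethoxyphenoxy)-5-methoxybenzene
Product: 17 3-[3-(3,5-dimethoxyphenoxy)-5-methoxyphenoxy]-2,2',4,4',6,6'-hexamethoxy-1,1'-biphenyl
Conditions: CuI (20 mol %), picolinic acid (40 mol %), K3PO4, DMSO, 110 °C, Ar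
Reagents that add atoms: none
Why: This Ullmann diaryl ether coupling uses the CuI/picolinic acid system, which tolerates phenols with two ortho substituents, and bromide 16 carries only meta substituents and no competing nucleophile.

**Step 9**
Reactants: 17 3-[3-(3,5-dimethoxyphenoxy)-5-methoxyphenoxy]-2,2',4,4',6,6'-hexamethoxy-1,1'-biphenyl
Product: 18 3-[3-(3,5-dihydroxyphenoxy)-5-hydroxyphenoxy]biphenyl-2,2',4,4',6,6'-hexol (target CNP0133338.0)
Conditions: BBr3 (about 2 equiv per OMe), CH2Cl2, −78 °C → rt, Ar; then MeOH/H2O, 0 °C
Reagents that add atoms: none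
Why: Lewis-acid cleavage of aryl methyl ethers by BBr3 (coordination at oxygen, bromide attack at methyl) should remove all nine methyl groups while leaving the diaryl ether and biaryl bonds intact.

**Compound list**
1 | 4-methoxy-6-methyl-2H-pyran-2-one | COc1cc(C)oc(=O)c1 | starting material
2 | 6-(bromomethyl)-4-methoxy-2H-pyran-2-one | COc1cc(CBr)oc(=O)c1 | intermediate
3 | lithium dienolate of 1, lithiated at the 6-methyl carbon (formed in the flask) | COc1cc(C[Li])oc(=O)c1 | intermediate
4 | 6,6'-(ethane-1,2-diyl)bis(4-methoxy-2H-pyran-2-one) | COc1cc(CCc2cc(OC)cc(=O)o2)oc(=O)c1 | intermediate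
5 | methyl (2E)-3-methoxy-7-(4-methoxy-2-oxo-2H-pyran-6-yl)-5-oxohept-2-enoate (formed in the flask) | COC(=O)/C=C(/OC)CC(=O)CCc1cc(OC)cc(=O)o1 | intermediate
6 | 6-[(2,6-dihydroxy-4-methoxyphenyl)methyl]-4-methoxy-2H-pyran-2-one (formed in the flask) | COc1cc(O)c(Cc2cc(OC)cc(=O)o2)c(O)c1 | intermediate
7 | methyl (2E)-6-(2,6-dihydroxy-4-methoxyphenyl)-3-methoxy-5-oxohex-2-enoate (formed in the flask) | COC(=O)/C=C(/OC)CC(=O)Cc1c(O)cc(OC)cc1O | intermediate
8 | 4,4'-dimethoxybiphenyl-2,2',6,6'-tetrol | COc1cc(O)c(-c2c(O)cc(OC)cc2O)c(O)c1 | intermediate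
9 | 2,2',4,4',6,6'-hexamethoxy-1,1'-biphenyl | COc1cc(OC)c(-c2c(OC)cc(OC)cc2OC)c(OC)c1 | intermediate
10 | N-[(2,2',4,4',6,6'-hexamethoxybiphenyl-3-yl)methylidene]-N-methylmethanaminium chloride (formed in the flask) | COc1cc(OC)c(-c2c(OC)cc(OC)c(C=[N+](C)C)c2OC)c(OC)c1.[Cl-] | intermediate
11 | 2,2',4,4',6,6'-hexamethoxybiphenyl-3-carbaldehyde | COc1cc(OC)c(-c2c(OC)cc(OC)c(C=O)c2OC)c(OC)c1 | intermediate
12 | 2,2',4,4',6,6'-hexamethoxybiphenyl-3-yl formate (formed in the flask) | COc1cc(OC)c(-c2c(OC)cc(OC)c(OC=O)c2OC)c(OC)c1 | intermediate
13 | 2,2',4,4',6,6'-hexamethoxybiphenyl-3-ol | COc1cc(OC)c(-c2c(OC)cc(OC)c(O)c2OC)c(OC)c1 | intermediate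
14 | 3,5-dimethoxyphenol | COc1cc(O)cc(OC)c1 | starting material
15 | 1,3-dibromo-5-methoxybenzene (3,5-dibromoanisole) | COc1cc(Br)cc(Br)c1 | starting material
16 | 1-bromo-3-(3,5-dimethoxyphenoxy)-5-methoxybenzene | COc1cc(OC)cc(Oc2cc(Br)cc(OC)c2)c1 | intermediate
17 | 3-[3-(3,5-dimethoxyphenoxy)-5-methoxyphenoxy]-2,2',4,4',6,6'-hexamethoxy-1,1'-biphenyl | COc1cc(OC)cc(Oc2cc(OC)cc(Oc3c(OC)cc(OC)c(-c4c(OC)cc(OC)cc4OC)c3OC)c2)c1 | intermediate
18 | 3-[3-(3,5-dihydroxyphenoxy)-5-hydroxyphenoxy]biphenyl-2,2',4,4',6,6'-hexol | Oc1cc(O)cc(Oc2cc(O)cc(Oc3c(O)cc(O)c(-c4c(O)cc(O)cc4O)c3O)c2)c1 | target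

**Step count**
Total steps: 9. Longest linear sequence: 8 steps (steps 1, 2, 3, 4, 5, 6, 8 and 9, from compound 1); step 7 is the one-step side branch to the ring A–ring B bromide.

**Steps most likely to fail**

Step 3 (proposed new method). Three processes could divert it. If both pyrones are open at once, the 1,4-diketone may undergo aldol closure to a cyclopentenone. After the first ring has formed, a phenoxide oxygen may add to the neighbouring ketone and dehydrate to a benzofuran. The sequence may also stall at the half-aromatized stage, because the second enolization has to occur next to an electron-rich bis-phenoxide. The fallback uses known chemistry, sets out from 14 and rejoins the route at 9, replacing steps 1–4. O-Methylation of 14 (MeI, K2CO3, acetone, reflux) would give 1,3,5-trimethoxybenzene F1. Iodination with N-iodosuccinimide (cat. CF3CO2H, MeCN, rt) would give 2-iodo-1,3,5-trimethoxybenzene F2. Classical Ullmann biaryl homocoupling of F2 (Cu powder, DMF, 150 °C) would give 9.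

Step 2. Proton transfer from the acidic CH2Br group of 2, or from the bridge of product 4, to dienolate 3 could lead to over-alkylation and decomposition of the bromide, and the ambident anion could react through C5 or oxygen. The fallback sets out from 2 and 1 and rejoins the route at 4. Arbuzov reaction of 2 with P(OEt)3 (neat, 120 °C) would give diethyl [(4-methoxy-2-oxo-2H-pyran-6-yl)methyl]phosphonate F3. Oxidation of the methyl group of 1 with SeO2 (dioxane, sealed tube, 160 °C) would give 4-methoxy-2-oxo-2H-pyran-6-carbaldehyde F4. Horner–Wadsworth–Emmons olefination of F4 with F3 (NaH, THF, 0 °C) would give 6,6'-[(E)-ethene-1,2-diyl]bis(4-methoxy-2H-pyran-2-one) F5. Hydrogenation of the exocyclic alkene (H2, Pd/C, EtOAc, rt), stopped after one equivalent, would give 4.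

Step 8. C–O bond formation at the doubly ortho-substituted, electron-rich phenoxide of 13 may be slow, so that oxidation of the phenoxide and hydrodebromination of the more valuable bromide 16 take over. The fallback changes the order of ether formation, so that the hindered phenol meets a cheap electrophile used in large excess and the last bond is made with an unhindered phenol. It sets out from 13 and rejoins the route at 17. Coupling of 13 with 15 (5 equiv; CuI, picolinic acid, K3PO4, DMSO, 110 °C) would give 3-(3-bromo-5-methoxyphenoxy)-2,2',4,4',6,6'-hexamethoxy-1,1'-biphenyl F6. A second Ullmann coupling of F6 with 14 under the conditions of step 7 would give 17.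

**Further compounds**
F1 | step 3 | 1,3,5-trimethoxybenzene | COc1cc(OC)cc(OC)c1
F2 | step 3 | 2-iodo-1,3,5-trimethoxybenzene | COc1cc(OC)c(I)c(OC)c1
F3 | step 2 | diethyl [(4-methoxy-2-oxo-2H-pyran-6-yl)methyl]phosphonate | CCOP(=O)(Cc1cc(OC)cc(=O)o1)OCC
F4 | step 2 | 4-methoxy-2-oxo-2H-pyran-6-carbaldehyde | COc1cc(C=O)oc(=O)c1
F5 | step 2 | 6,6'-[(E)-ethene-1,2-diyl]bis(4-methoxy-2H-pyran-2-one) | COc1cc(/C=C/c2cc(OC)cc(=O)o2)oc(=O)c1
F6 | step 8 | 3-(3-bromo-5-methoxyphenoxy)-2,2',4,4',6,6'-hexamethoxy-1,1'-biphenyl | COc1cc(Br)cc(Oc2c(OC)cc(OC)c(-c3c(OC)cc(OC)cc3OC)c2OC)c1
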